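The runs were computed with made-up constants, and the scatter is random.

Count the partner before you touch west, the very flask asked about.

- west: left-handed substrate 0.021 M; right-handed substrate 0.021 M; partner 0.021 M; protic impurity 1.05 mM; free catalyst 82 µM; temperature 20 °C; the very flask that is asked about, followed so far
- flask: left-handed substrate 0.021 M; partner 0.0210 M; protic impurity 1.05 mM; free catalyst 82 µM; right-handed substrate 0.021 M; temperature 20 °C; time 15 h

west run (percent of the left-handed substrate and right-handed substrate together charged)

| time / h | left-handed product / % | left-handed substrate / % |
|---|---|---|
| 1.33 | 16.2 | 34.0 |
| 2.00 | 19.9 | 30.0 |
| 3.00 | 23.2 | 26.5 |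
| 5.00 | 27.1 | 23.5 |
| 10.0 | 30.2 | 19.4 |
| 15.0 | 31.6 | 18.5 |

(standard deviation of a reading: 0.3 percentage points)

- elm: change nothing and wait 8.0 h more
- alder: at 15 h take out 90% of the left-handed product then present, then wait 8.0 h
- ash: at 15 h raise the temperature by 20 K, then wait 8.0 h
- cedar: at 15 h add free catalyst, 100% of the amount charged, then wait 8.0 h
- larch: at 15 h add partner, 50.0% of the amount charged, then wait 8.0 h

- free catalyst is single-handed; left-handed substrate and right-handed substrate are mirror images of each other, charged as a racemate, each of them at the stated concentration
- left-handed product that was removed still counts
- the numbers in the tables scatter with a standard deviation of 0.3 percentage points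
- additions bring no volume worth counting

- left-handed product, in percent of the left-handed substrate and right-handed substrate together first charged, at 15 h
- which option adds most left-handed product ("none" when 2 percentage points or less is all one gets) (elm / alder / ash / cedar / larch / none)
- left-handed product present, with what was taken out counted in, in percent of the left-handed substrate and right-handed substrate together first charged, after alder
- left-handed product present, with what was taken out counted in, in percent of the left-handed substrate and right-handed substrate together first charged, after cedar

- **In the flask now:** west reads 31.6% left-handed product and 18.5% left-handed substrate at 15.0 h, together 50.1%, so no substrate has gone astray beyond the scatter. Take 31.6% as my answer for now.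
- **The balance to keep:** free partner is the charge, less the protic impurity counted one for one, less the product made; in west at 15.0 h that is 0.00668 M.
- **What runs short:** west holds 0.00777 M left-handed substrate, so free partner, being less than that substrate, is the limiting reagent against it.
- **Why west has slowed:** the drop in rate from the first gap between readings to the last, a factor of about 19.7, reads larger than the factor of 3.62 in free partner times left-handed substrate between 1.33 h and 15.0 h. Put the difference down to a fading catalyst.
- **What to leave alone:** do not pull product, add partner or warm west; I expect none of these to help a fading catalyst.
- **What to do:** add free catalyst. Free partner is worth 15.9% of the substrates charged, which by my balance caps left-handed product at 47.5%. That is my ceiling, not a forecast of the gain.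
- **The forecast:** it gives 31.6% now, cedar as best, 32% after alder and 37% after cedar, on the ground that “fresh catalyst restarts conversion, limited by remaining partner”.

**Result:** west gives 31.7% now, and cedar is best at 37.6%, against 32.0% after alder. Free catalyst stood at 4.29% of its charge at 15.0 h.

    partner + free catalyst + left-handed substrate → free catalyst + left-handed product (k = 2.50 × 10⁵ M⁻² h⁻¹, Ea = 40.0 kJ mol⁻¹)
    partner + free catalyst + right-handed substrate → free catalyst + right-handed product (k = 5100 M⁻² h⁻¹, Ea = 49.0 kJ mol⁻¹)
    partner + protic impurity → quenched reagent (k = 3600 M⁻¹ h⁻¹, Ea = 42.0 kJ mol⁻¹)
    free catalyst → spent catalyst (k = 0.210 h⁻¹, Ea = 100 kJ mol⁻¹)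
    (constants at 20 °C)

Taking right-handed product from the balance leaves west 29.8% of its partner, and the flask holds 30%. The neighbour charged with 0.084 M of partner balances to 71.0% of its charge, and it holds 71%.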